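The target is a 5-deoxyflavan-3-ol whose C4 carries C2 of piceatannol. The C4–aryl bond is cut biomimetically (flavan-3,4-diol plus stilbene), and ring C is then unzipped at O1–C2 to a flat, achiral 2′-hydroxychalcone, commercial isoliquiritigenin. The key step is a one-pot two-enzyme cascade: chalcone isomerase adds the ring A phenol oxygen O1 to the enone β-carbon C2 (6-endo oxa-Michael, sets C2), with a face selectivity that small catalysts do not match on the unprotected chalcone, and flavanone 3-hydroxylase then oxygenates C3 trans to ring B. It exploits the ortho-acylphenol of ring A: the C4 carbonyl activates the closure, directs the C3 oxidation and later becomes the leaving group for the stilbene.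

Key step: step 1

Remark: both enzymes are taken as catalysts from routine heterologous expression in Escherichia coli; all carbon of the target comes from the two commercial starting materials.

Step 1
Reactants: 1 isoliquiritigenin [(E)-1-(2,4-dihydroxyphenyl)-3-(4-hydroxyphenyl)prop-2-en-1-one]
Product: 3 (2R,3R)-garbanzol [(2R,3R)-3,7-dihydroxy-2-(4-hydroxyphenyl)chroman-4-one], via (2S)-liquiritigenin 2 (not isolated)
Conditions: chalcone isomerase (legume type 2 enzyme, EC 5.5.1.6) and flavanone 3-hydroxylase (2-oxoglutarate-dependent non-haem iron dioxygenase, EC 1.14.11.9), as isolated enzymes or resting cells expressing both; disodium 2-oxoglutarate, FeSO4 (cat.), sodium ascorbate, catalase, air; KH2PO4/K2HPO4 buffer pH 7.0 with 5% DMSO, 30 °C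
Reagents that add atoms: dioxygen, O=O
Why: Chalcone isomerase binds the chalcone and delivers the deprotonated ring A phenol oxygen O1 to one enantiotopic face of the enone β-carbon C2 (intramolecular oxa-Michael addition, then protonation of the enolate at C3), which should give (2S)-liquiritigenin 2. The closest known reaction type is the native reaction of this enzyme class itself, since legume type 2 isomerases accept 6′-deoxychalcones, and the hydroxylation that follows is the native C3 oxygenation of (2S)-flavanones by 2-oxoglutarate-dependent dioxygenases. Ring C closes in the 6-endo-trig mode. C2 is fixed by the active site of the isomerase, and C3 by the hydroxylase, whose iron-oxo species abstracts the C3 hydrogen trans to ring B and returns hydroxyl with retention, so the 3-hydroxyl should end up trans to the aryl group (2R,3R; the descriptor at C2 changes only because the priorities change). The step needs enantioface selection over the racemic background closure, and the substrate secures this: without a 6′-hydroxyl the 2′-phenol is tied to the carbonyl by a hydrogen bond, so uncatalysed cyclisation at neutral pH is slow. Immediate consumption of 2 by the hydroxylase should also draw the reversible oxa-Michael equilibrium forward and keep the flavanone from racemising by ring opening.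

Step 2
Reactants: 3 (2R,3R)-garbanzol
Product: 4 (2R,3S,4R)-2-(4-hydroxyphenyl)chromane-3,4,7-triol (the 2,3-trans-3,4-trans flavan-3,4-diol)
Conditions: NaBH4 (excess), EtOH, 0 °C to rt, argon; then H2O at 0 °C, pH held near 7, EtOAc
Reagents that add atoms: none
Why: Borohydride reduction of the C4 aryl ketone: hydride should add axially to the half-chair ring C to give the equatorial 4-hydroxyl (3,4-trans, 4R) while C2 and C3 are untouched; the C4 configuration is erased again in step 3, so its selectivity is not critical.

Step 3
Reactants: 4 (2R,3S,4R)-2-(4-hydroxyphenyl)chromane-3,4,7-triol; 5 piceatannol [4-[(E)-2-(3,5-dihydroxyphenyl)ethenyl]benzene-1,2-diol]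
Product: 6 (2R,3S,4S)-4-[2-[(E)-2-(3,4-dihydroxyphenyl)ethenyl]-4,6-dihydroxyphenyl]-2-(4-hydroxyphenyl)chromane-3,7-diol (target)
Conditions: 5 (4 equiv), 0.1 M HCl in H2O/EtOH (1:1), rt, argon, dark; Sephadex LH-20 (EtOH)
Reagents that add atoms: none
Why: Biomimetic acid-catalysed condensation of a flavan-3,4-diol with a phenol (an SN1 Friedel–Crafts alkylation): loss of water from C4 gives a benzylic cation stabilised by O1 and the 7-hydroxyl of ring A, which C2 of the resorcinol ring (ring D) of 5, ortho to one hydroxyl and para to the other, should attack on the face anti to the neighbouring 3-hydroxyl, so that C4 is set 3,4-trans (4S) under control of C3, while the excess of 5 holds back self-condensation.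

Compound list
1 | isoliquiritigenin, (E)-1-(2,4-dihydroxyphenyl)-3-(4-hydroxyphenyl)prop-2-en-1-one | O=C(/C=C/c1ccc(O)cc1)c1ccc(O)cc1O | starting material
2 | (2S)-liquiritigenin, (2S)-7-hydroxy-2-(4-hydroxyphenyl)chroman-4-one | Oc1ccc([C@H]2Oc3cc(O)ccc3C(=O)C2)cc1 | intermediate
3 | (2R,3R)-garbanzol, (2R,3R)-3,7-dihydroxy-2-(4-hydroxyphenyl)chroman-4-one | Oc1ccc([C@H]2Oc3cc(O)ccc3C(=O)[C@@H]2O)cc1 | intermediate
4 | (2R,3S,4R)-2-(4-hydroxyphenyl)chromane-3,4,7-triol | Oc1ccc([C@H]2Oc3cc(O)ccc3[C@@H](O)[C@@H]2O)cc1 | intermediate
5 | piceatannol, 4-[(E)-2-(3,5-dihydroxyphenyl)ethenyl]benzene-1,2-diol | Oc1cc(O)cc(/C=C/c2ccc(O)c(O)c2)c1 | starting material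
6 | (2R,3S,4S)-4-[2-[(E)-2-(3,4-dihydroxyphenyl)ethenyl]-4,6-dihydroxyphenyl]-2-(4-hydroxyphenyl)chromane-3,7-diol | Oc1ccc([C@H]2Oc3cc(O)ccc3[C@@H](c3c(O)cc(O)cc3/C=C/c3ccc(O)c(O)c3)[C@@H]2O)cc1 | target

Total step count: 3. Longest linear sequence: 3 steps (1 to 3 to 4 to 6).

Steps most likely to fail

First, step 1. The dioxygenase may turn over the 5-deoxyflavanone only slowly or lose activity through iron-mediated oxidation, so that the cascade stalls at 2. It may also oxidise 3 further by desaturation to the flavonol. The fallback replaces the enzymes by reagent chemistry and sets out from 1. NaH and chloromethyl methyl ether in DMF at 0 °C should give (E)-1-[2,4-bis(methoxymethoxy)phenyl]-3-[4-(methoxymethoxy)phenyl]prop-2-en-1-one F1. Juliá–Colonna epoxidation (poly-L-leucine, urea–hydrogen peroxide, DBU, THF, rt) should then give [(2R,3S)-3-[4-(methoxymethoxy)phenyl]oxiran-2-yl][2,4-bis(methoxymethoxy)phenyl]methanone F2. HCl in MeOH at 50 °C removes the three acetals, and the freed ring A phenol opens the epoxide at the benzylic carbon with inversion (6-endo, favoured by the para-oxygen of ring B). The fallback comes back to the route at 3.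

Second, step 3. Under reversible protic ionisation the C4 cation may be captured at other nucleophilic sites (C4 of ring D between the two hydroxyls, the stilbene alkene, or ring A of 4 or 6). This would give regioisomers and oligomers and erode the 3,4-trans selectivity.

Third, step 2. In the basic borohydride medium the 4′-phenoxide may open ring C through a quinone methide and epimerise C2. The phenoxide-deactivated ketone may also be reduced sluggishly, and the diol may self-condense if the quench turns acidic. The fallback is a biocatalytic reduction at neutral pH and sets out from 3. Dihydroflavonol 4-reductase (NADPH-dependent reductase, EC 1.1.1.219; NADPH recycled with glucose dehydrogenase and D-glucose, KH2PO4/K2HPO4 buffer pH 6.5, 30 °C) should give the 3,4-cis diol (2R,3S,4S)-2-(4-hydroxyphenyl)chromane-3,4,7-triol F3. Under the conditions of step 3 it ionises to the same C4 cation as 4 and so comes back to the route at 6.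

Further compounds
F1 | step 1 | (E)-1-[2,4-bis(methoxymethoxy)phenyl]-3-[4-(methoxymethoxy)phenyl]prop-2-en-1-one | COCOc1ccc(/C=C/C(=O)c2ccc(OCOC)cc2OCOC)cc1
F2 | step 1 | [(2R,3S)-3-[4-(methoxymethoxy)phenyl]oxiran-2-yl][2,4-bis(methoxymethoxy)phenyl]methanone | O=C(c1ccc(OCOC)cc1OCOC)[C@@H]1O[C@H]1c1ccc(OCOC)cc1
F3 | step 2 | (2R,3S,4S)-2-(4-hydroxyphenyl)chromane-3,4,7-triol | Oc1ccc([C@H]2Oc3cc(O)ccc3[C@H](O)[C@@H]2O)cc1
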